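## Retrosynthetic overview
1. Huazhongilexin ⇐ global desilylation/debenzylation ⇐ the 2,5-trans-diaryl-THF, formed last by acid-promoted 5-exo etherification of a 1,4-diol (C7–OH onto a C7′ benzylic cation), which is 2,3-trans and thermodynamically all-trans.
2. That 1,4-diol ⇐ LiAlH4 opening of a trans-3,4-disubstituted γ-butyrolactone, which is the first ring formed.
3. The lactone's C3/C7 centres ⇐ ketoreductase dynamic kinetic resolution of a β-keto-lactone (aldol, then oxidation).
4. The lactone's C4 centre ⇐ Fráter–Seebach anti-alkylation of an (R)-β-hydroxy ester from Ru-BINAP hydrogenation, then Lemieux–Johnson cleavage and lactol oxidation. Starting materials are acetosyringone and syringaldehyde.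

**Assumptions (one line):** (S)-BINAP delivers the (R)-3-aryl-3-hydroxy ester (CIP priority reversal relative to alkyl analogues). A commercial KRED giving the (S)-carbinol with dynamic resolution at C3 is found on screening. Ar = 4-(benzyloxy)-3,5-dimethoxyphenyl; phenols are carried as benzyl ethers.

## Route

**Step 1**
Reactants: 1 acetosyringone
Product: 2 1-[4-(benzyloxy)-3,5-dimethoxyphenyl]ethan-1-one
Conditions: BnBr, K2CO3, DMF, 60 °C
Reagents that add atoms: benzyl bromide, BrCc1ccccc1
Why: Williamson O-alkylation masks the phenol for the later enolate, hydrogenation and reduction steps.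

**Step 2**
Reactants: 2
Product: 3 methyl 3-[4-(benzyloxy)-3,5-dimethoxyphenyl]-3-oxopropanoate
Conditions: (MeO)2CO, NaH, THF, reflux (cat. MeOH)
Reagents that add atoms: dimethyl carbonate, COC(=O)OC
Why: Claisen-type methoxycarbonylation of the methyl ketone enolate; the product is driven forward as its stabilised enolate.

**Step 3**
Reactants: 3
Product: 4 methyl (3R)-3-[4-(benzyloxy)-3,5-dimethoxyphenyl]-3-hydroxypropanoate
Conditions: H2 (10 atm), RuCl2[(S)-BINAP] (1 mol%), MeOH, 50 °C
Reagents that add atoms: none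
Why: Noyori asymmetric hydrogenation through ester-chelated Ru sets the first stereocentre (C7′, R) with high ee.

**Step 4**
Reactants: 4
Product: 5 methyl (2S,3R)-2-allyl-3-[4-(benzyloxy)-3,5-dimethoxyphenyl]-3-hydroxypropanoate (anti)
Conditions: LDA (2.2 equiv), THF, –78 → –20 °C; then allyl bromide, DMPU, –20 → 0 °C
Reagents that add atoms: allyl bromide, C=CCBr
Why: Fráter–Seebach alkylation of the chelated dianion occurs anti to the aryl group, so C7′ controls C8′ (2S, which is R in the final numbering).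

**Step 5**
Reactants: 5
Product: 6 methyl (2S,3R)-2-allyl-3-[Ar]-3-(triethylsilyloxy)propanoate
Conditions: TESOTf, 2,6-lutidine, CH2Cl2, –78 → 0 °C
Reagents that add atoms: triethylsilyl triflate, CC[Si](CC)(CC)OS(=O)(=O)C(F)(F)F
Why: Silylation blocks C7′–OH so that only one lactol can form later; no stereocentre is touched.

**Step 6**
Reactants: 6
Product: 7 (2R)-2-{(R)-[Ar][(triethylsilyl)oxy]methyl}pent-4-en-1-ol
Conditions: LiAlH4, THF, 0 °C
Reagents that add atoms: none
Why: Ester-to-primary-alcohol hydride reduction; the silyl ether and both stereocentres are unaffected.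

**Step 7**
Reactants: 7
Product: 8 (4R)-4-{(R)-[Ar][(triethylsilyl)oxy]methyl}oxolan-2-ol (lactol, anomeric mixture)
Conditions: OsO4 (5 mol%), NaIO4, 2,6-lutidine, dioxane/H2O 3:1, rt
Reagents that add atoms: sodium periodate (oxygen source), [Na+].[O-][I](=O)(=O)=O
Why: Lemieux–Johnson cleavage of the terminal alkene gives the aldehyde, which closes onto the primary alcohol to form the five-membered lactol; C8′ is not involved.

**Step 8**
Reactants: 8
Product: 9 (4R)-4-{(R)-[Ar][(triethylsilyl)oxy]methyl}oxolan-2-one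
Conditions: TEMPO (10 mol%), PhI(OAc)2, CH2Cl2, rt
Reagents that add atoms: none
Why: TEMPO/BAIB oxidation converts the lactol to the γ-lactone with no change at the stereocentres.

**Step 9**
Reactants: 10 syringaldehyde
Product: 11 4-(benzyloxy)-3,5-dimethoxybenzaldehyde
Conditions: BnBr, K2CO3, DMF, 60 °C
Reagents that add atoms: benzyl bromide, BrCc1ccccc1
Why: Williamson O-alkylation prepares the aldehyde partner for the aldol.

**Step 10**
Reactants: 9 lactone, 11 aldehyde
Product: 12 (3S,4R)-3-[hydroxy(Ar)methyl]-4-{(R)-[Ar][(triethylsilyl)oxy]methyl}oxolan-2-one (C7 epimer mixture)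
Conditions: LDA (1.1 equiv), THF, –78 °C; then 11, –78 °C
Reagents that add atoms: none
Why: Lactone-enolate aldol; the aldehyde approaches anti to the bulky C4 substituent, giving 3,4-trans (C3 = S), while C7 forms as a mixture that is funnelled in Steps 11 and 12.

**Step 11**
Reactants: 12
Product: 13 3-(4-benzyloxy-3,5-dimethoxybenzoyl)-4-{(R)-[Ar][(triethylsilyl)oxy]methyl}oxolan-2-one (keto/enol; C3 epimerising)
Conditions: Dess–Martin periodinane, NaHCO3, CH2Cl2, rt
Reagents that add atoms: none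
Why: Oxidation removes the C7 ambiguity and gives an acidic, rapidly epimerising β-keto-lactone suited to dynamic resolution.

**Step 12**
Reactants: 13
Product: 14 (3S,4R)-3-[(S)-hydroxy(Ar)methyl]-4-{(R)-[Ar][(triethylsilyl)oxy]methyl}oxolan-2-one
Conditions: ketoreductase (NADPH-dependent oxidoreductase), NADP+ (cat.), glucose/GDH, KPi buffer pH 7.5, 15% DMSO, 30 °C
Reagents that add atoms: none
Why: Enzymatic dynamic kinetic resolution: C3 epimerises at pH 7.5 while the KRED delivers hydride to one face of the ketone, setting C7 (S) and C3 (S, trans to C4) in a single step.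

**Step 13**
Reactants: 14
Product: 15 (2R,3R)-2-{(S)-hydroxy(Ar)methyl}-3-{(R)-[Ar][(triethylsilyl)oxy]methyl}butane-1,4-diol
Conditions: LiAlH4, THF, 0 °C (Rochelle-salt quench)
Reagents that add atoms: none
Why: Hydride reduction opens the lactone to the two primary alcohols (C9, C9′) without touching any stereocentre.

**Step 14**
Reactants: 15
Product: 16 the 1,4-bis(TBDPS) ether of 15 (C7–OH free, C7′–OTES)
Conditions: TBDPSCl (2.4 equiv), imidazole, DMF, rt
Reagents that add atoms: tert-butyldiphenylsilyl chloride, CC(C)(C)[Si](Cl)(c1ccccc1)c1ccccc1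
Why: The bulky silyl chloride reacts selectively with the two primary alcohols. This prevents lariciresinol-type 7′,9-cyclisation and leaves one free nucleophilic carbinol of the correct (S) configuration.

**Step 15**
Reactants: 16
Product: 17 (2S,3R,4R,5S)-2,5-bis(Ar)-3,4-bis[(tert-butyldiphenylsilyloxy)methyl]tetrahydrofuran
Conditions: CSA (10 mol%), CH2Cl2, 0 °C → rt
Reagents that add atoms: none
Why: Acid-promoted cyclodehydrative etherification: the C7′–OSiEt3 ionises to the electron-rich benzylic cation, which is captured 5-exo by the C7–OH. Capture gives 2,3-trans at the new centre, C7 keeps its S configuration, and all-trans is also the thermodynamic isomer, so the product is (2S,5S).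

**Step 16**
Reactants: 17
Product: 18 (2S,3R,4R,5S)-2,5-bis(Ar)-3,4-bis(hydroxymethyl)tetrahydrofuran
Conditions: TBAF, THF, 0 °C → rt
Reagents that add atoms: none
Why: Fluoride cleaves the primary silyl ethers; no base-sensitive groups remain.

**Step 17**
Reactants: 18
Product: 19 Huazhongilexin, (2S,3R,4R,5S)-2,5-bis(4-hydroxy-3,5-dimethoxyphenyl)-3,4-bis(hydroxymethyl)tetrahydrofuran
Conditions: H2 (1 atm), 10% Pd/C, EtOAc/EtOH, rt, short reaction time
Reagents that add atoms: none
Why: Aryl benzyl ether hydrogenolysis is much faster than cleavage of the hindered benzylic THF C–O bonds, so the ring and its stereocentres are retained.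

## Compound list
1 | acetosyringone | CC(=O)c1cc(OC)c(O)c(OC)c1 | starting material
2 | 1-[4-(benzyloxy)-3,5-dimethoxyphenyl]ethanone | CC(=O)c1cc(OC)c(OCc2ccccc2)c(OC)c1 | intermediate
3 | methyl 3-[Ar]-3-oxopropanoate | COC(=O)CC(=O)c1cc(OC)c(OCc2ccccc2)c(OC)c1 | intermediate
4 | methyl (3R)-3-[Ar]-3-hydroxypropanoate | COC(=O)C[C@@H](O)c1cc(OC)c(OCc2ccccc2)c(OC)c1 | intermediate
5 | methyl (2S,3R)-2-allyl-3-[Ar]-3-hydroxypropanoate | COC(=O)[C@@H](CC=C)[C@@H](O)c1cc(OC)c(OCc2ccccc2)c(OC)c1 | intermediate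
6 | TES ether of 5 | COC(=O)[C@@H](CC=C)[C@@H](O[Si](CC)(CC)CC)c1cc(OC)c(OCc2ccccc2)c(OC)c1 | intermediate
7 | (2R)-2-{(R)-[Ar](TESO)methyl}pent-4-en-1-ol | OC[C@@H](CC=C)[C@@H](O[Si](CC)(CC)CC)c1cc(OC)c(OCc2ccccc2)c(OC)c1 | intermediate
8 | lactol | OC1C[C@@H]([C@@H](O[Si](CC)(CC)CC)c2cc(OC)c(OCc3ccccc3)c(OC)c2)CO1 | intermediate
9 | (4R)-4-{(R)-[Ar](TESO)methyl}oxolan-2-one | O=C1C[C@@H]([C@@H](O[Si](CC)(CC)CC)c2cc(OC)c(OCc3ccccc3)c(OC)c2)CO1 | intermediate
10 | syringaldehyde | O=Cc1cc(OC)c(O)c(OC)c1 | starting material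
11 | 4-(benzyloxy)-3,5-dimethoxybenzaldehyde | O=Cc1cc(OC)c(OCc2ccccc2)c(OC)c1 | intermediate
12 | aldol adduct (C7 epimers, 3,4-trans) | O=C1[C@H](C(O)c2cc(OC)c(OCc3ccccc3)c(OC)c2)[C@@H]([C@@H](O[Si](CC)(CC)CC)c2cc(OC)c(OCc3ccccc3)c(OC)c2)CO1 | intermediate
13 | 3-aroyl-lactone (C3 epimerising) | O=C1C(C(=O)c2cc(OC)c(OCc3ccccc3)c(OC)c2)[C@@H]([C@@H](O[Si](CC)(CC)CC)c2cc(OC)c(OCc3ccccc3)c(OC)c2)CO1 | intermediate
14 | (3S,4R)-3-[(S)-hydroxy(Ar)methyl]-4-{(R)-[Ar](TESO)methyl}oxolan-2-one | O=C1[C@H]([C@H](O)c2cc(OC)c(OCc3ccccc3)c(OC)c2)[C@@H]([C@@H](O[Si](CC)(CC)CC)c2cc(OC)c(OCc3ccccc3)c(OC)c2)CO1 | intermediate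
15 | (2R,3R)-2-{(S)-hydroxy(Ar)methyl}-3-{(R)-[Ar](TESO)methyl}butane-1,4-diol | OC[C@H]([C@@H](O[Si](CC)(CC)CC)c1cc(OC)c(OCc2ccccc2)c(OC)c1)[C@H](CO)[C@H](O)c1cc(OC)c(OCc2ccccc2)c(OC)c1 | intermediate
16 | 1,4-bis-TBDPS ether of 15 | CC(C)(C)[Si](c1ccccc1)(c1ccccc1)OC[C@H]([C@@H](O[Si](CC)(CC)CC)c1cc(OC)c(OCc2ccccc2)c(OC)c1)[C@H](CO[Si](c1ccccc1)(c1ccccc1)C(C)(C)C)[C@H](O)c1cc(OC)c(OCc2ccccc2)c(OC)c1 | intermediate
17 | bis-TBDPS, bis-benzyl THF | COc1cc([C@H]2O[C@H](c3cc(OC)c(OCc4ccccc4)c(OC)c3)[C@@H](CO[Si](c5ccccc5)(c5ccccc5)C(C)(C)C)[C@@H]2CO[Si](c5ccccc5)(c5ccccc5)C(C)(C)C)cc(OC)c1OCc1ccccc1 | intermediate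
18 | bis-benzyl THF diol | COc1cc([C@H]2O[C@H](c3cc(OC)c(OCc4ccccc4)c(OC)c3)[C@@H](CO)[C@@H]2CO)cc(OC)c1OCc1ccccc1 | intermediate
19 | Huazhongilexin | COc1cc([C@H]2O[C@H](c3cc(OC)c(O)c(OC)c3)[C@@H](CO)[C@@H]2CO)cc(OC)c1O | target

## Totals
Total steps: 17. Longest linear sequence: 16 steps (acetosyringone → target). The aldehyde 11 is a one-step convergent branch.

## Three steps most likely to fail
1. **Step 12 (KRED dynamic kinetic resolution).** The bulky, poorly soluble substrate may not match any commercial KRED for both C7 and C3. Fallback: skip Steps 11–12. Separate the C7 epimers of aldol adduct 12 by chromatography, invert the (7R) epimer by Mitsunobu reaction with p-nitrobenzoic acid followed by K2CO3/MeOH, and carry 14 forward.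
2. **Step 15 (cyclodehydration).** The mismatched diastereomer or a lariciresinol-type ring could form. Fallback: remove the TES group (K2CO3, MeOH) and cyclise by Mitsunobu reaction (PPh3, DIAD). The diol is (7S,7′R), so SN2 inversion at C7′ with the C7–OH as nucleophile gives the (2S,5S) ring.
3. **Step 4 (Fráter–Seebach anti-alkylation of an aryl substrate).** The diastereoselectivity may be below 95:5. Fallback: allylate β-keto ester 3 at carbon, then set C7′ and C8′ together by Ru-catalysed dynamic kinetic resolution hydrogenation and carry the anti isomer forward.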